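**Strategy.** Guaiane numbering, primes for the spiro half. The cyclohexene C2–C1=C10–C14–C15′–C4′ joining the two guaianolides contains an aldol motif: the C2 carbinol lies β to the C3′ ketone through spiro C4′, and C1=C10 is the enone-type alkene of a 2,3-dione. The ring is therefore grown from a dispiro cyclobutane C10–C14–C15′–C4′, the crossed [2+2] photoadduct of dehydrozaluzanin C and its 2-silyloxy dienone derivative. Fluoride unmasks the diosphenolate; strain-driven retro-Michael cleavage of C10–C4′ and aldol reclosure of C4′ onto C2 expand four to six atoms, setting the C1=C10 alkene, the C2 carbinol and the C4′ spiro centre at once.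

Key step: step 8

Remark: the carbinol carbons of 2 (at C3) and 6 (at C2) are drawn as the α epimers expected from attack on the convex face; both are oxidised to carbonyl carbons later, so this assignment has no consequence.

**Step 1**
Reactants: 1 dehydrocostus lactone
Product: 2 epi-zaluzanin C (α-hydroxyl at C3 of dehydrocostus lactone)
Conditions: SeO2 (0.3 equiv), t-BuOOH (2 equiv), CH2Cl2, 0 °C to rt
Reagents that add atoms: selenium dioxide, O=[Se]=O (oxygen donor, turned over); tert-butyl hydroperoxide, CC(C)(C)OO (terminal oxygen source)
Why: Selenium dioxide allylic hydroxylation (ene reaction, then [2,3]-sigmatropic shift) should favour the cyclopentane methylene C3 next to the C4(15) methylene and deliver oxygen on the convex α face, a centre that the next oxidation removes again.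

**Step 2**
Reactants: 2 epi-zaluzanin C
Product: 3 dehydrozaluzanin C
Conditions: Dess–Martin periodinane (1.2 equiv), CH2Cl2, 0 °C to rt
Reagents that add atoms: none
Why: Dess–Martin oxidation of the allylic alcohol to the cross-conjugated enone is neutral and fast, so the exocyclic methylene groups and the lactone are untouched.

**Step 3**
Reactants: 3 dehydrozaluzanin C
Product: 4 trimethylsilyl dienol ether of dehydrozaluzanin C (C2=C3–OSiMe3)
Conditions: LiN(SiMe3)2 (1.1 equiv) premixed with Me3SiCl (1.5 equiv), THF, −78 °C (in situ quench)
Reagents that add atoms: chlorotrimethylsilane, C[Si](C)(C)Cl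
Why: Kinetic enolisation with in situ O-silylation can only occur at C2, the sole enolisable position of the ketone (C4 is sp2), and the hindered amide at −78 °C should not add to the methylene lactone or the enone.

**Step 4**
Reactants: 4 trimethylsilyl dienol ether
Product: 6 α-ketol (α-hydroxyl at C2 of dehydrozaluzanin C), via silyloxy epoxide 5 (not isolated)
Conditions: dimethyldioxirane (1.05 equiv, acetone solution), CH2Cl2, −78 °C; then 10% aqueous citric acid, THF, 0 °C
Reagents that add atoms: dimethyldioxirane, CC1(C)OO1
Why: Rubottom oxidation: the dioxirane should epoxidise the electron-rich silyl enol ether C2=C3 far faster than the 1,1-disubstituted or acceptor-substituted alkenes, from the convex α face, and mild acid collapses the silyloxy epoxide to the α-hydroxy ketone, whose C2 centre is erased in the following oxidation.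

**Step 5**
Reactants: 6 α-ketol
Product: 8 diosphenol (C1=C2 enol of the vicinal dione), via vicinal dione 7 (not isolated)
Conditions: Dess–Martin periodinane (1.1 equiv), CH2Cl2, 0 °C; used at once in the following silylation
Reagents that add atoms: none
Why: Dess–Martin oxidation of the α-ketol gives the vicinal dione, which as a cyclopentane-1,2-dione with a single α-hydrogen (at C1) should enolise spontaneously to the diosphenol conjugated with the C10(14) methylene.

**Step 6**
Reactants: 8 diosphenol
Product: 9 tert-butyldimethylsilyl ether of the diosphenol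
Conditions: t-BuMe2SiOTf (1.2 equiv), 2,6-lutidine (2 equiv), CH2Cl2, −78 °C
Reagents that add atoms: tert-butyldimethylsilyl trifluoromethanesulfonate, CC(C)(C)[Si](C)(C)OS(=O)(=O)C(F)(F)F
Why: Standard silyl ether formation on the acidic enol hydroxyl with a silyl triflate and a hindered pyridine base masks the diosphenol, gives a compound that can be chromatographed and leaves the electrophilic alkenes alone.

**Step 7**
Reactants: 9 silyl dienol ether; 3 dehydrozaluzanin C
Product: 10 dispiro cyclobutane photoadduct (cyclobutane C10–C14–C15′–C4′; both new spiro centres undefined)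
Conditions: thioxanthone (10 mol %), 405 nm LED, degassed CH2Cl2 (0.02 M in the silyl dienol ether, dehydrozaluzanin C in threefold excess and the unreacted part recovered), −40 °C
Reagents that add atoms: none
Why: Triplet-sensitised crossed [2+2] photocycloaddition of a 1,3-diene with an electron-poor 1,1-disubstituted alkene, a fully atom-economic union of the two partners: thioxanthone should transfer energy only to the extended dienone, whose terminal C14 bonds to C15′ of the enone to give the best-stabilised 1,4-biradical (allyl-type radical over C10–C1–C2, tertiary α-keto radical at C4′), which closes head-to-head at C10–C4′, while −40 °C suppresses the thermal [4+2] reaction; the two new spiro centres need no control because both become sp2 in the key step.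

**Step 8**
Reactants: 10 dispiro cyclobutane photoadduct
Product: 14 target dimer CNP0269880.2, via diosphenolate 11 (not isolated), via ring-opened enolate 12 (not isolated), via tertiary alkoxide 13 (not isolated)
Conditions: Bu4NF (1.05 equiv), THF (0.005 M), −78 to −20 °C; then AcOH (1.5 equiv), −78 °C
Reagents that add atoms: none
Why: Proposed new method: fluoride cleaves the Si–O bond to give the diosphenolate, whose enolate C1=C2(O−) is β,γ to the strained C10–C4′ bond, so an E1cB-type retro-Michael fragmentation releases the cyclobutane strain (about 26 kcal/mol) and the congestion of two adjacent quaternary carbons and gives the C3′ enolate, still tied through C15′–C14 to a 1(10)-ene-2,3-dione. The enolate carbon C4′ then adds to the C2 carbonyl, the only ketone within reach, closing the cyclohexene C2–C1=C10–C14–C15′–C4′ by a 6-(enolexo)-exo-trig aldol to the tertiary alkoxide, which the quench protonates; overall this is a formal anion-accelerated 1,3-shift of C4′ from C10 to C2. The closest known reaction types are the oxyanion-accelerated vinylcyclobutane–cyclohexene rearrangement and the fragmentation–reclosure sequences of [2+2] photoadducts (De Mayo retro-aldol, retro-Mannich/Mannich), here transposed to a retro-Michael/aldol pair. At C4′ the new bond should form on the convex α face of the cis-fused hydroazulene enolate, anti to the C5′–C6′ bond; at C2 the non-chelating tetrabutylammonium ion allows an open transition state with the enolate oxygen antiperiplanar to the C2 carbonyl oxygen, which places the C2 oxygen trans to C3′ on the new ring and, given α attack at C4′, puts C4′ on the β face of C2 as in the target. The step needs the intramolecular aldol to outrun loss of the dienolate across C14–C15′ and intermolecular Michael additions to the three exocyclic acceptors, which the three-atom tether, low temperature and high dilution should secure, and the reversibility of the aldol lets a C2 epimer re-equilibrate.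

**Compound list**

1 | dehydrocostus lactone (guaia-4(15),10(14),11(13)-trien-12,6α-olide; 1α-H, 5α-H, 6β-H, 7α-H) | C=C1CC[C@@H]2[C@@H]([C@@H]3[C@H]1CCC3=C)OC(=O)C2=C | starting material
2 | epi-zaluzanin C (3α-hydroxy derivative of 1) | C=C1CC[C@@H]2[C@@H]([C@@H]3[C@H]1C[C@@H](O)C3=C)OC(=O)C2=C | intermediate
3 | dehydrozaluzanin C (3-oxo derivative of 1) | C=C1CC[C@@H]2[C@@H]([C@@H]3[C@H]1CC(=O)C3=C)OC(=O)C2=C | intermediate
4 | 3-(trimethylsilyloxy)guaia-2,4(15),10(14),11(13)-tetraen-12,6α-olide | C=C1CC[C@@H]2[C@@H]([C@@H]3[C@H]1C=C(O[Si](C)(C)C)C3=C)OC(=O)C2=C | intermediate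
5 | 2α,3α-epoxy-3β-(trimethylsilyloxy) derivative of 4 (silyloxy epoxide) | C=C1CC[C@@H]2[C@@H]([C@@H]3[C@H]1[C@H]4O[C@@]4(O[Si](C)(C)C)C3=C)OC(=O)C2=C | intermediate (not isolated)
6 | 2α-hydroxydehydrozaluzanin C (α-ketol) | C=C1CC[C@@H]2[C@@H]([C@@H]3[C@H]1[C@@H](O)C(=O)C3=C)OC(=O)C2=C | intermediate
7 | 2-oxodehydrozaluzanin C (2,3-dione, keto form) | C=C1CC[C@@H]2[C@@H]([C@@H]3[C@H]1C(=O)C(=O)C3=C)OC(=O)C2=C | intermediate (not isolated)
8 | diosphenol: 2-hydroxy-3-oxoguaia-1,4(15),10(14),11(13)-tetraen-12,6α-olide | C=C1CC[C@@H]2[C@@H]([C@@H]3C1=C(O)C(=O)C3=C)OC(=O)C2=C | intermediate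
9 | 2-(tert-butyldimethylsilyloxy) ether of 8 | C=C1CC[C@@H]2[C@@H]([C@@H]3C1=C(O[Si](C)(C)C(C)(C)C)C(=O)C3=C)OC(=O)C2=C | intermediate
10 | dispiro cyclobutane: C10 of 9 and C4′ of 3 joined directly and through C14–C15′; mixture at the two new spiro carbons | C=C1C(=O)C(O[Si](C)(C)C(C)(C)C)=C2[C@H]1[C@H]1OC(=O)C(=C)[C@@H]1CCC23CCC34C(=O)C[C@H]3C(=C)CC[C@H]5C(=C)C(=O)O[C@@H]5[C@H]34 | intermediate
11 | tetrabutylammonium diosphenolate of desilylated 10 | C=C1C(=O)C([O-])=C2[C@H]1[C@H]1OC(=O)C(=C)[C@@H]1CCC23CCC34C(=O)C[C@H]3C(=C)CC[C@H]5C(=C)C(=O)O[C@@H]5[C@H]34.CCCC[N+](CCCC)(CCCC)CCCC | intermediate (not isolated)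
12 | ring-opened C3′ enolate: 1(10)-ene-2,3-dione half linked C14–C15′ to the C3′(O−)=C4′ enolate half (tetrabutylammonium salt) | C=C1C(=O)C(=O)C2=C(CCC3=C([O-])C[C@H]4C(=C)CC[C@H]5C(=C)C(=O)O[C@@H]5[C@H]43)CC[C@H]3C(=C)C(=O)O[C@@H]3[C@@H]12.CCCC[N+](CCCC)(CCCC)CCCC | intermediate (not isolated)
13 | tetrabutylammonium C2 alkoxide of the target | C=C1C(=O)[C@]2([O-])C3=C(CC[C@H]4C(=C)C(=O)O[C@@H]4[C@@H]13)CC[C@]21C(=O)C[C@H]2C(=C)CC[C@H]3C(=C)C(=O)O[C@@H]3[C@H]21.CCCC[N+](CCCC)(CCCC)CCCC | intermediate (not isolated)
14 | target CNP0269880.2: 2α-hydroxy-3-oxoguaia-1(10),4(15),11(13)-trien-12,6α-olide joined C2–C4′ (β on C2, α on C4′) and C14–C15′ to 3′-oxoguaia-10′(14′),11′(13′)-dien-12′,6′α-olide | C=C1C(=O)[C@]2(O)C3=C(CC[C@H]4C(=C)C(=O)O[C@@H]4[C@@H]13)CC[C@]21C(=O)C[C@H]2C(=C)CC[C@H]3C(=C)C(=O)O[C@@H]3[C@H]21 | target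

**Step count.** Total: 8 steps. Longest linear sequence: 8 steps (1 → 14); the dehydrozaluzanin C used in step 7 is taken from the same sequence.

**Steps most likely to fail**

Step 8 (proposed new method). The opened enolate may fragment into the two monomers by loss of the dienolate across C14–C15′, oligomerise by intermolecular Michael addition, or close with poor facial selectivity at C2. The fallback sets out from 10 and uses known chemistry. Heating 10 in toluene at 110 °C should effect the thermal vinylcyclobutane–cyclohexene rearrangement, a 1,3-shift of C4′ from C10 to C2 across the silyloxy-substituted allyl unit, which is favoured because the breaking bond is strained and carries radical-stabilising groups at both ends. This gives the 2-O-silyl ether of the target F1. HF·pyridine in THF at 0 °C then cleaves the silyl ether and the fallback comes back to the route at 14.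

Step 7. The biradical may close 1,6 instead of 1,4, the excited dienone may add to the lactone methylene of the enone partner instead of the enone methylene, or it may self-dimerise. The fallback sets out from 9 and 3 and replaces photochemistry by two polar steps. A Yb(OTf)3-catalysed inverse-electron-demand hetero-Diels–Alder reaction (CH2Cl2, −40 °C) uses enone 3 as the 1-oxadiene and the terminal C10=C14 bond of 9 as the electron-rich partner. It should give the spiro 2-alkenyl-3,4-dihydro-2H-pyran F2 (bonds O3′–C10 and C15′–C14). A Lewis-acid-mediated 1,3 O-to-C rearrangement (Me2AlCl, CH2Cl2, −78 °C), a known ring contraction of 2-alkenyl dihydropyrans to acyl cyclobutanes, then moves C10 from O3′ to C4′ and comes back to the route at 10. The competing [3,3] pathway of F2 would have to be held back by the low temperature.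

Step 5. The free diosphenol may be over-oxidised or may dimerise by Diels–Alder reaction during oxidation and isolation. The fallback sets out from 6 and never liberates 8. t-BuMe2SiOTf and 2,6-lutidine give the 2α-silyloxy ketone F3. LiN(SiMe3)2 and Me3SiCl (THF, −78 °C) give the tetrasubstituted bis-silyl enediol ether F4. Saegusa–Ito dehydrogenation (Pd(OAc)2, MeCN, rt) then introduces C1=C2 by β-hydride elimination from C1 and comes back to the route at 9.

**Further compounds**

F1 | step 8 | 2-O-(tert-butyldimethylsilyl) ether of the target | C=C1C(=O)[C@]2(O[Si](C)(C)C(C)(C)C)C3=C(CC[C@H]4C(=C)C(=O)O[C@@H]4[C@@H]13)CC[C@]21C(=O)C[C@H]2C(=C)CC[C@H]3C(=C)C(=O)O[C@@H]3[C@H]21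
F2 | step 7 | spiro dihydropyran hetero-Diels–Alder adduct of 9 and 3 (ring O3′–C3′=C4′–C15′–C14–C10; C10 undefined) | C=C1C(=O)C(O[Si](C)(C)C(C)(C)C)=C2[C@H]1[C@H]1OC(=O)C(=C)[C@@H]1CCC23CCC4=C(O3)C[C@H]3C(=C)CC[C@H]5C(=C)C(=O)O[C@@H]5[C@H]34
F3 | step 5 | 2α-(tert-butyldimethylsilyloxy)dehydrozaluzanin C | C=C1CC[C@@H]2[C@@H]([C@@H]3[C@H]1[C@@H](O[Si](C)(C)C(C)(C)C)C(=O)C3=C)OC(=O)C2=C
F4 | step 5 | 2-(tert-butyldimethylsilyloxy)-3-(trimethylsilyloxy)guaia-2,4(15),10(14),11(13)-tetraen-12,6α-olide | C=C1CC[C@@H]2[C@@H]([C@@H]3[C@H]1C(O[Si](C)(C)C(C)(C)C)=C(O[Si](C)(C)C)C3=C)OC(=O)C2=C
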